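**Stopped, not slow.** Slowness was not what I found when you asked for a quick number on the order in coupling partner. The spring flask showed 27.7% product at its first reading, 10.0 s, and averaged 28.0% over its readings. The midnight flask, with more partner charged, averaged 40.3%. The early rates were unresolved, so I read the plateaus.

in all of them: substrate 0.14 M; free catalyst 0.35 mol%
- spring: coupling partner 1.1 equiv; the very flask that is asked about, followed so far
- midnight: coupling partner 1.7 equiv; run made earlier
- flask: coupling partner 1.10 equiv

spring run (percent of the substrate charged)

| time / s | product / % | substrate / % |
|---|---|---|
| 10.0 | 27.7 | 72.8 |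
| 20.0 | 27.9 | 71.3 |
| 30.0 | 28.4 | 71.5 |
| 50.0 | 27.7 | 71.6 |
| 80.0 | 27.7 | 70.7 |
| 90.0 | 28.6 | 71.8 |

midnight run (percent of the substrate charged)

| time / min | product / % | substrate / % |
|---|---|---|
| 0.500 | 39.2 | 60.7 |
| 1.00 | 40.5 | 58.9 |
| 1.33 | 40.5 | 59.9 |
| 2.00 | 40.6 | 59.5 |
| 2.50 | 40.9 | 59.0 |
| 3.00 | 40.3 | 59.7 |

(readings scatter by 0.5 percentage points)

- apparent order in coupling partner when 10% of the substrate are converted (percent change of the rate of making product for one percent more coupling partner charged)

**The turnover budget.** I took the rate as proportional to substrate, partner and free catalyst, with free catalyst dying first-order whatever the mixture held (catalyst deactivation). Let a be substrate left per substrate charged, b partner left on that scale, f the free share of catalyst, and I the sum of dx/(ab) up to conversion x. Then f falls in step with I. The spring flask stopped at I = 0.347; this is the turnover budget B, the I at which f reaches zero. Carried to the midnight flask, B predicted a stop at 40.1%, and I read 40.3%.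

**The order.** At 10% conversion in the asked flask, I = 0.101, which left f = 71.1%. Partner itself contributed 1.10. By a midpoint estimate, the catalyst spared by more partner added 0.425, giving 1.53. The forecast was 1.5, from 1.15 to 1.75: “More partner also means less catalyst has died by that conversion”.

**What came.** The flask gave 1.5.

    free catalyst → spent catalyst (k = 0.286 s⁻¹)
    substrate + coupling partner + free catalyst → free catalyst + product (k = 1470 M⁻² s⁻¹)

In the spring flask at 0.0319 min, free catalyst had a half-life of 2.4 s by its loss to spent catalyst, while coupling partner had 0.23 min by the coupling step, 5.75 times longer. The budget of 0.347 was used up with both reagents remaining: at 4.00 min free catalyst stood at 0%, substrate at 71.7% and coupling partner at 74%.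

The data were generated by integration for an exercise, and the scatter is random.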